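Millimolar per minute is the unit to reckon in: the flask has the catalyst, ligand and second-substrate charges of cedar and oak, and those two runs differ in starting material. Elm, with 0.66 mM added ligand, stays aside.

in all of them: free catalyst 0.40 mM

| charge | starting material | second substrate | added ligand | remark | time |
|---|---|---|---|---|---|
| cedar | 10 mM | 20 mM | 0.33 mM | run made earlier |  |
| oak | 40 mM | 20 mM | 0.33 mM | run made earlier |  |
| elm | 20 mM | 20 mM | 0.66 mM | run made earlier |  |
| flask | 20 mM | 20.0 mM | 0.33 mM |  | 10 min |

| run | time / min | target / % |
|---|---|---|
| cedar | 0.417 | 10 |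
| cedar | 1.33 | 30 |
| cedar | 2.00 | 44 |
| cedar | 3.00 | 59 |
| cedar | 5.00 | 79 |
| cedar | 6.00 | 91 |
| oak | 1.00 | 11 |
| oak | 2.00 | 17 |
| oak | 3.00 | 33 |
| oak | 4.00 | 39 |
| oak | 5.00 | 50 |
| oak | 6.00 | 56 |
| elm | 0.500 | 9 |
| elm | 0.833 | 11 |
| elm | 1.50 | 23 |
| elm | 3.00 | 41 |
| elm | 6.00 | 71 |

(standard deviation of a reading: 2 percentage points)



- amount of target in percent of the starting material charged, at 1.0 min, 4.0 min and 10 min

1. Read the early rates. Cedar makes 2.26 mM min⁻¹ of target up to 1.33 min, and oak makes 4.40 mM min⁻¹ up to 3.00 min.

2. Go to logarithms. The log of the rate ratio over the log of the charge ratio gives an order of 0.482.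

3. Carry that power to the flask's charge: the rate is 3.15 mM min⁻¹, so 1.0 min gives 15.8%. This is the weak link, since the same straight line claims 158% at 10 min, more than the charge holds.

4. Reforge it with rate = V·A/(K+A), where A is the starting material present. Integrated, this reads K·ln(charge/left) + converted = V·t. Cedar at 5.00 min and oak at 6.00 min give a reading of K = 12.3 mM and V = 5.41 mM min⁻¹. Dividing V by the catalyst charge gives the turnover rate 13.5 min⁻¹, the top turnover frequency at this ligand charge. Turnover rate × catalyst charge × time is the clock, V·t, in millimolar.

5. My figures for the flask follow. The starting rate gives 16.8% at 1.0 min. Conversion of 50% takes 3.42 min, and the rate there carries it to 57.1% at 4.0 min. Solving the logarithm for what is left gives 1.24 mM, then 1.12 mM, so 94.4% at 10 min.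

The forecast, from the same runs, says 16.5%, 59% and 95%, noting that “the order in starting material is well below one”. Its figures differ slightly from mine.

The simulation gives 16.4%, 58.6% and 96.1%.

    starting material + free catalyst ⇌ catalyst intermediate A (K = 4900 M⁻¹, k = 40.0 M⁻¹ s⁻¹)
    catalyst intermediate A → free catalyst + target (k = 0.230 s⁻¹)
    second substrate + free catalyst ⇌ catalyst intermediate B (K = 16.0 M⁻¹, k = 44.0 M⁻¹ s⁻¹)
    catalyst intermediate B → free catalyst + second product (k = 0.320 s⁻¹)
    free catalyst + added ligand ⇌ idle complex, settled at all times (K = 2500 M⁻¹)

Watch the clock as you repeat the run. At 5.00 min the flask has 27.1 mM on it and stands at 69.3% target. The largest single effect on the flask's target at 10 min is the backward run from catalyst intermediate B to second substrate and free catalyst : without that step the same flask gives 90.8% against 96.1%. Half the free catalyst over the full 10 min puts the same 27.1 mM on the clock, and that flask reads 68.5% target.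

The numbers in the tables were generated by integration for an exercise.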